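Ring A (C4a, C5, C6, C7, C8, C8a) bears oxygen on C5, C7 and C8a and carbon on C4a, C6 and C8. This is the alternation of a folded 3,5,7-triketo ester, and the trans C2-aryl/C3-hydroxyl pair of ring C is a trans-epoxide opened at C2 by the oxygen on C8a.
Disconnections: the three MOM ethers come off last. Before that, C4a–C5 (Claisen) and O1–C2 (epoxide opening) are cut together, which leads back to an open-chain epoxy triketo ester.
The chain is cut at C4–C4a (diketo ester trianion plus (2R,3S)-glycidic ester), at C8–C8a (β-keto ester dianion plus acetyl donor) and at C6–C7 (self-Claisen condensation of a methyl 3-arylpropanoate, which brings in both benzyl groups at once).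
Ring order: ring B and the two benzyl arenes are bought, then ring A forms first and ring C second in one flask. The only source of chirality is a catalytic asymmetric epoxidation of the cinnamate.

Key step: step 7

Remark: flavonoid numbering (O1, C2, C3, C4, C4a, C5 to C8, C8a) is used for the corresponding atoms of all open-chain compounds. The open-chain β-dicarbonyl compounds are handled as mixtures of keto–enol tautomers and of epimers at C6 and C8, which is harmless because both carbons become sp2 in ring A.
Assumption: the L-series ketone catalyst of step 5 is taken as prepared from L-sorbose by the sequence established for its D-fructose-derived enantiomer, and as a catalyst it is not counted in the steps.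

Step 1
Reactants: 1 methyl 3-(4-hydroxyphenyl)propanoate
Product: 2 methyl 3-[4-(methoxymethoxy)phenyl]propanoate
Conditions: MOMCl, i-Pr2NEt, CH2Cl2, 0 °C to rt
Reagents that add atoms: chloromethyl methyl ether (MOMCl), COCCl
Why: Base-mediated O-alkylation of the phenol (MOM ether formation) masks the acidic OH as an acetal that is inert to NaH, LiN(i-Pr)2 and Mg(OCH3)2 and is removed by acid at the end.

Step 2
Reactants: 2 methyl 3-[4-(methoxymethoxy)phenyl]propanoate (two molecules)
Product: 3 methyl 2-[4-(methoxymethoxy)benzyl]-5-[4-(methoxymethoxy)phenyl]-3-oxopentanoate (racemic)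
Conditions: NaH (0.6 equiv), MeOH (cat.), THF, reflux; then AcOH, 0 °C
Reagents that add atoms: none
Why: In this self-Claisen condensation the enolate of one ester molecule acylates a second one to form C6–C7 and places both 4-alkoxybenzyl groups (on C6 and C8) in one operation, the equilibrium being pulled by deprotonation of the β-keto ester, and the racemic centre C6 disappears later on aromatisation.

Step 3
Reactants: 3 methyl 2-[4-(methoxymethoxy)benzyl]-5-[4-(methoxymethoxy)phenyl]-3-oxopentanoate
Product: 5 methyl 2,4-bis[4-(methoxymethoxy)benzyl]-3,5-dioxohexanoate, via dilithium dienolate 4 (not isolated)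
Conditions: LiN(i-Pr)2 (2.3 equiv), THF, −78 to 0 °C; MeC(O)N(OMe)Me (1.1 equiv), −78 to −20 °C; then AcOH
Reagents that add atoms: N-methoxy-N-methylacetamide, CC(=O)N(C)OC
Why: This is the γ-acylation of a β-keto ester dianion combined with the Weinreb ketone synthesis: the second deprotonation can only occur at the γ-CH2 (C8), this most nucleophilic carbon attacks the amide to form C8–C8a, and the chelated tetrahedral adduct survives until the quench, which suppresses proton transfer and double acylation.

Step 4
Reactants: 6 methyl (E)-3-(4-hydroxyphenyl)prop-2-enoate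
Product: 7 methyl (E)-3-[4-(methoxymethoxy)phenyl]prop-2-enoate
Conditions: MOMCl, i-Pr2NEt, CH2Cl2, 0 °C to rt
Reagents that add atoms: chloromethyl methyl ether (MOMCl), COCCl
Why: MOM ether formation by O-alkylation of the phenol keeps ring B a strong para donor, which later speeds up the electrophilic epoxidation and directs the epoxide opening to C2.

Step 5
Reactants: 7 methyl (E)-3-[4-(methoxymethoxy)phenyl]prop-2-enoate
Product: 8 methyl (2R,3S)-3-[4-(methoxymethoxy)phenyl]oxirane-2-carboxylate
Conditions: 4,5-di-O-acetyl-1,2-O-isopropylidene-β-L-erythro-2,3-hexodiulo-2,6-pyranose (30 mol %), KHSO5 (as 2KHSO5·KHSO4·K2SO4), NaHCO3, Bu4NHSO4 (cat.), MeCN/aq. Na2H2EDTA, 0 °C to rt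
Reagents that add atoms: potassium peroxymonosulfate (KHSO5), [K+].[O-]S(=O)(=O)OO
Why: In this Shi-type epoxidation with the ester-competent diacetate ketone the chiral dioxirane made in situ transfers oxygen stereospecifically to the electron-rich trans-cinnamate through a spiro transition state, and since the D-series ketone attacks the face that leads to (2S,3R)-glycidates (the sense of (R,R)-stilbene oxide), the L-series ketone should set both centres as (2R,3S).

Step 6
Reactants: 5 methyl 2,4-bis[4-(methoxymethoxy)benzyl]-3,5-dioxohexanoate (2 equiv), 8 methyl (2R,3S)-3-[4-(methoxymethoxy)phenyl]oxirane-2-carboxylate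
Product: 10 methyl 2,4-bis[4-(methoxymethoxy)benzyl]-7-{(2R,3S)-3-[4-(methoxymethoxy)phenyl]oxiran-2-yl}-3,5,7-trioxoheptanoate, via trilithium trienolate 9 (not isolated)
Conditions: 5, LiN(i-Pr)2 (3.3 equiv per 5), THF, −78 to 0 °C; 8 (0.5 equiv), −78 °C; then AcOH, −78 °C, pH 7 phosphate work-up, rapid filtration over buffered silica
Reagents that add atoms: none
Why: In this crossed Claisen condensation of a 3,5-diketo ester trianion the last-formed terminal enolate carbon (C4a) is the most nucleophilic site and attacks the ester carbonyl of 8 (forms C4–C4a) at −78 °C far faster than any anion opens the epoxide or removes the poorly acidic oxirane H3, so both stereocentres are carried over, while the second equivalent of 9 takes up the acidic C4a proton of the product.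

Step 7
Reactants: 10 methyl 2,4-bis[4-(methoxymethoxy)benzyl]-7-{(2R,3S)-3-[4-(methoxymethoxy)phenyl]oxiran-2-yl}-3,5,7-trioxoheptanoate
Product: 12 (2R,3R)-3,5,7-trihydroxy-6,8-bis[4-(methoxymethoxy)benzyl]-2-[4-(methoxymethoxy)phenyl]chroman-4-one, via acylphloroglucinol epoxide 11 (not isolated)
Conditions: Mg(OCH3)2 (4 equiv), MeOH–THF 1:1 (degassed, Ar), 0 to 40 °C; then AcOH, 0 °C
Reagents that add atoms: none
Why: Proposed new method: Mg(OCH3)2 turns 10 into a chelated polyenolate, the central carbon C4a of the C4/C8a diketonate adds to the ester carbonyl C5, methoxide leaves, and the 2-acylcyclohexane-1,3,5-trione so formed tautomerises irreversibly to the acylphloroglucinol 11, which closes ring A in the 6-(enolendo)-exo-trig mode. One of the two equivalent ortho phenoxides of 11 then attacks the benzylic epoxide carbon C2 anti to the breaking C2–O bond and forms O1–C2, which closes ring C in the 6-endo-tet mode; should the enolate oxygen on C8a open the epoxide before ring A exists, the same O1–C2 bond results and C4a stays nucleophilic as a vinylogous enolate carbon, so that both orders converge on 12. The closest known reaction types are the base-mediated Claisen cyclisation of 3,5,7-triketo esters to acylphloroglucinols and the cyclisation of 2'-hydroxychalcone epoxides to trans-dihydroflavonols, and what is new is their coupling in one flask on a chain that carries the epoxide through the aromatisation. C3 keeps its R configuration because its C–O bond is never broken, and the new centre C2 is set as R by inversion of the S benzylic carbon, while a looser cation-like opening would still close to the diequatorial 2,3-trans ring under the control of C3. Claisen folding must win over aldol and lactone folding: attack of C6 on C4 would leave C6 quaternary (benzyl plus ester) so that this reversible aldol cannot aromatise, and the enol lactone is reopened by methoxide, so that both side equilibria drain into 11. Attack at C2 must win over 5-exo attack at C3 and over methanolysis, which should be secured by the 4-alkoxyphenyl donor on C2, by coordination of magnesium to the epoxide oxygen and to O4, and by the coplanarity of C4=O with ring A that the chelate to the second ortho oxygen enforces, and the electron-rich oxido ring A lowers the acidity of H3 and so shields C3 from epimerisation.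

Step 8
Reactants: 12 (2R,3R)-3,5,7-trihydroxy-6,8-bis[4-(methoxymethoxy)benzyl]-2-[4-(methoxymethoxy)phenyl]chroman-4-one
Product: 13 gericudranin D, (2R,3R)-3,5,7-trihydroxy-6,8-bis(4-hydroxybenzyl)-2-(4-hydroxyphenyl)chroman-4-one
Conditions: aq. HCl (3 M)/MeOH 1:10, 45 °C
Reagents that add atoms: none
Why: Acid-catalysed acetal exchange with methanol (MOM cleavage) frees the three phenols, and the (2R,3R) configuration should be kept because C3 is not enolised in dilute acid and the diequatorial 2,3-trans arrangement is the thermodynamically preferred one.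

Compound list
1 | methyl 3-(4-hydroxyphenyl)propanoate | COC(=O)CCc1ccc(O)cc1 | starting material
2 | methyl 3-[4-(methoxymethoxy)phenyl]propanoate | COC(=O)CCc1ccc(OCOC)cc1 | intermediate
3 | methyl 2-[4-(methoxymethoxy)benzyl]-5-[4-(methoxymethoxy)phenyl]-3-oxopentanoate (racemic) | COC(=O)C(Cc1ccc(OCOC)cc1)C(=O)CCc1ccc(OCOC)cc1 | intermediate
4 | dilithium dienolate of 3 (deprotonated at C6 and C8) | [Li+].[Li+].COC([O-])=C(Cc1ccc(OCOC)cc1)C([O-])=CCc1ccc(OCOC)cc1 | intermediate
5 | methyl 2,4-bis[4-(methoxymethoxy)benzyl]-3,5-dioxohexanoate (epimers, tautomers) | COC(=O)C(Cc1ccc(OCOC)cc1)C(=O)C(Cc1ccc(OCOC)cc1)C(C)=O | intermediate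
6 | methyl (E)-3-(4-hydroxyphenyl)prop-2-enoate | COC(=O)/C=C/c1ccc(O)cc1 | starting material
7 | methyl (E)-3-[4-(methoxymethoxy)phenyl]prop-2-enoate | COC(=O)/C=C/c1ccc(OCOC)cc1 | intermediate
8 | methyl (2R,3S)-3-[4-(methoxymethoxy)phenyl]oxirane-2-carboxylate | COC(=O)[C@@H]1O[C@H]1c1ccc(OCOC)cc1 | intermediate
9 | trilithium trienolate of 5 (deprotonated at C6, C8 and C4a) | [Li+].[Li+].[Li+].COC([O-])=C(Cc1ccc(OCOC)cc1)C([O-])=C(Cc1ccc(OCOC)cc1)C([O-])=C | intermediate
10 | methyl 2,4-bis[4-(methoxymethoxy)benzyl]-7-{(2R,3S)-3-[4-(methoxymethoxy)phenyl]oxiran-2-yl}-3,5,7-trioxoheptanoate (epimers at C6 and C8, tautomers) | COC(=O)C(Cc1ccc(OCOC)cc1)C(=O)C(Cc1ccc(OCOC)cc1)C(=O)CC(=O)[C@@H]1O[C@H]1c1ccc(OCOC)cc1 | intermediate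
11 | {(2R,3S)-3-[4-(methoxymethoxy)phenyl]oxiran-2-yl}{2,4,6-trihydroxy-3,5-bis[4-(methoxymethoxy)benzyl]phenyl}methanone (present as its magnesium phenoxide) | O=C(c1c(O)c(Cc2ccc(OCOC)cc2)c(O)c(Cc2ccc(OCOC)cc2)c1O)[C@@H]1O[C@H]1c1ccc(OCOC)cc1 | intermediate
12 | (2R,3R)-3,5,7-trihydroxy-6,8-bis[4-(methoxymethoxy)benzyl]-2-[4-(methoxymethoxy)phenyl]chroman-4-one | O=C1c2c(O)c(Cc3ccc(OCOC)cc3)c(O)c(Cc3ccc(OCOC)cc3)c2O[C@H](c2ccc(OCOC)cc2)[C@H]1O | intermediate
13 | gericudranin D, (2R,3R)-3,5,7-trihydroxy-6,8-bis(4-hydroxybenzyl)-2-(4-hydroxyphenyl)chroman-4-one | O=C1c2c(O)c(Cc3ccc(O)cc3)c(O)c(Cc3ccc(O)cc3)c2O[C@H](c2ccc(O)cc2)[C@H]1O | target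

Total step count: 8. Longest linear sequence: 6 steps (1, 2, 3, 6, 7, 8).

Steps most likely to fail

1. Step 7.
- **What may go wrong:** the epoxide may open at C3 (5-exo) or be opened by methanol before ring A exists. Methoxide may cleave the chain by retro-Claisen attack. The product may epimerise or be oxidised by air under the basic conditions.
- **Fallback:** known chemistry in which ring A is bought instead of folded and the benzyl groups come last. It sets out from 8 and comes back to the route at 13.
- Phloroglucinol is protected with MOMCl and i-Pr2NEt to give 1,3,5-tris(methoxymethoxy)benzene F1.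
- Directed ortho-lithiation (n-BuLi, THF, 0 °C) gives 2,4,6-tris(methoxymethoxy)phenyllithium F2.
- Acylation of F2 with 8 at −78 °C (AcOH quench) gives the protected chalcone epoxide {(2R,3S)-3-[4-(methoxymethoxy)phenyl]oxiran-2-yl}[2,4,6-tris(methoxymethoxy)phenyl]methanone F3. Its doubly ortho-substituted carbonyl resists a second addition.
- HCl in methanol removes the four acetals, and a freed ortho phenol closes ring C at the benzylic carbon. This is the established acid-induced deprotection–cyclisation of protected chalcone epoxides to trans-dihydroflavonols, and it gives (2R,3R)-aromadendrin F4.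
- A ZnCl2-mediated double Friedel–Crafts C-benzylation of C6 and C8 with 4-hydroxybenzyl alcohol in dioxane, a reaction type known for 5,7-dihydroxyflavanones, then gives 13.

2. Step 6.
- **What may go wrong:** the third deprotonation may be incomplete. Proton transfer from the acidic product to the trianion may stall the reaction. The epoxide may open prematurely during quench and isolation.
- **Fallback:** a less charged nucleophile is used, with the ester masked as a lactone. It sets out from 5 and comes back to the route at 10.
- 5 is lactonised with DBU in toluene at 80 °C, a known cyclisation of 2,4-disubstituted 3,5-diketo esters, to give 4-hydroxy-3,5-bis[4-(methoxymethoxy)benzyl]-6-methyl-2H-pyran-2-one F5.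
- Two equivalents of LiN(i-Pr)2 give the dilithium pyrone dianion F6, deprotonated at the 4-OH and at the 6-methyl group.
- F6 is acylated at carbon by 8 at −78 °C (AcOH quench) to give 4-hydroxy-3,5-bis[4-(methoxymethoxy)benzyl]-6-(2-{(2R,3S)-3-[4-(methoxymethoxy)phenyl]oxiran-2-yl}-2-oxoethyl)-2H-pyran-2-one F7.
- Mg(OCH3)2 in methanol opens the lactone of F7 by methanolysis, a known unmasking of 2-pyrones to triketo esters. This gives 10 directly in the flask of step 7.

3. Step 5.
- **What may go wrong:** the facial selectivity may be insufficient. The ketone catalyst may decompose before conversion is complete. The electron-rich epoxide may be opened hydrolytically in the aqueous medium.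
- **Fallback:** enzyme-controlled kinetic resolution replaces catalyst-controlled oxygen transfer. It sets out from 7 and comes back to the route at 8.
- 7 is epoxidised with dimethyldioxirane made in situ (KHSO5, acetone, NaHCO3, MeCN–H2O) to give racemic methyl trans-3-[4-(methoxymethoxy)phenyl]oxirane-2-carboxylate F8.
- A lipase (from Serratia marcescens, toluene/pH 8 buffer, NaHSO3) hydrolyses the (2S,3R)-ester selectively, a resolution type well established for 3-(4-alkoxyphenyl)glycidic esters, and leaves 8 in the organic phase.

Further compounds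
F1 | step 7 | 1,3,5-tris(methoxymethoxy)benzene | COCOc1cc(OCOC)cc(OCOC)c1
F2 | step 7 | 2,4,6-tris(methoxymethoxy)phenyllithium | [Li]c1c(OCOC)cc(OCOC)cc1OCOC
F3 | step 7 | {(2R,3S)-3-[4-(methoxymethoxy)phenyl]oxiran-2-yl}[2,4,6-tris(methoxymethoxy)phenyl]methanone | O=C(c1c(OCOC)cc(OCOC)cc1OCOC)[C@@H]1O[C@H]1c1ccc(OCOC)cc1
F4 | step 7 | (2R,3R)-aromadendrin, (2R,3R)-3,5,7-trihydroxy-2-(4-hydroxyphenyl)chroman-4-one | O=C1c2c(O)cc(O)cc2O[C@H](c2ccc(O)cc2)[C@H]1O
F5 | step 6 | 4-hydroxy-3,5-bis[4-(methoxymethoxy)benzyl]-6-methyl-2H-pyran-2-one | CC1=C(Cc2ccc(OCOC)cc2)C(O)=C(Cc2ccc(OCOC)cc2)C(=O)O1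
F6 | step 6 | dilithium pyrone dianion (F5 deprotonated at the 4-OH and the 6-methyl group) | [Li+].[Li+].[CH2-]C1=C(Cc2ccc(OCOC)cc2)C([O-])=C(Cc2ccc(OCOC)cc2)C(=O)O1
F7 | step 6 | 4-hydroxy-3,5-bis[4-(methoxymethoxy)benzyl]-6-(2-{(2R,3S)-3-[4-(methoxymethoxy)phenyl]oxiran-2-yl}-2-oxoethyl)-2H-pyran-2-one | O=C(CC1=C(Cc2ccc(OCOC)cc2)C(O)=C(Cc2ccc(OCOC)cc2)C(=O)O1)[C@@H]1O[C@H]1c1ccc(OCOC)cc1
F8 | step 5 | racemic methyl trans-3-[4-(methoxymethoxy)phenyl]oxirane-2-carboxylate (both enantiomers) | COC(=O)[C@@H]1O[C@H]1c1ccc(OCOC)cc1.COC(=O)[C@H]1O[C@@H]1c1ccc(OCOC)cc1
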